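**Plan**

- Retrosynthesis first cuts the two aryl–CH2 bonds on central ring B. Each goes back to an ortho-quinone methide released from a phenolic Mannich base. This leaves dienone ring A, butyrylphloroglucinol (ring B) and the 8-butyryl chromene (ring C).
- Ring C is cut at O1–C2 and C4–C4a to a 1,1-dimethylpropargyl ether on the chelated oxygen of bis-MOM butyrylphloroglucinol. Ring A is cut at the C4–geranyl bond to methylphloroacetophenone and a geranyl carbonate.
- Feature used: in ring C the pyran oxygen O1 sits on C8a, directly beside the butyryl-bearing C8. It is the formerly chelated oxygen, so an ether placed on that oxygen fixes the annulation mode.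
- Forward order: butyrylphloroglucinol, bis-MOM ether, propargyl ether, thermal cascade that closes the pyran (the only ring made), MOM removal, aminomethylation and quinone-methide union with ring B, second aminomethylation and union with ring A.
- Stereochemistry: the single stereocentre (C4 of ring A, R) comes from a ligand-controlled Pd-catalysed dearomative geranylation. The E alkene comes from geraniol. No later step touches either.

Key step: step 4

Remark: the descriptor 4R refers to the enol tautomer of ring A as drawn, and the ligand antipode that gives 4R in step 11 is chosen by a first assay of the sense of induction.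

**Route**

Step 1
Reactants: 1 phloroglucinol; 2 butyryl chloride
Product: 3 1-(2,4,6-trihydroxyphenyl)butan-1-one (butyrylphloroglucinol)
Conditions: AlCl3 (3.5 equiv), CH2Cl2/MeNO2, 0 °C to 40 °C; then ice/1 M HCl
Reagents that add atoms: none
Why: Friedel–Crafts acylation of the electron-rich triol at one of three equivalent carbons, after which the aluminium chelate of the product ketone is deactivated, so a second acylation should stay minor.

Step 2
Reactants: 3 butyrylphloroglucinol
Product: 4 1-[2-hydroxy-4,6-bis(methoxymethoxy)phenyl]butan-1-one
Conditions: MOMCl (2.2 equiv), iPr2NEt (2.5 equiv), CH2Cl2, 0 °C to rt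
Reagents that add atoms: chloromethyl methyl ether, COCCl
Why: Base-mediated O-alkylation caps the para hydroxyl and one ortho hydroxyl, the usual outcome for 2,4,6-trihydroxyaryl ketones, while the hydroxyl hydrogen-bonded to the ketone is the least nucleophilic and stays free.

Step 3
Reactants: 4 the bis-MOM phenol; 5 2-methylbut-3-yn-2-ol
Product: 7 1-[2-(2-methylbut-3-yn-2-yloxy)-4,6-bis(methoxymethoxy)phenyl]butan-1-one, via propargyl trifluoroacetate 6 (not isolated)
Conditions: 5, (CF3CO)2O, DBU, MeCN, −5 °C; then 4, DBU, CuCl2·2H2O (1 mol %), MeCN, −5 °C to rt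
Reagents that add atoms: none
Why: Copper-catalysed propargylic etherification, in which a copper acetylide of 6 loses trifluoroacetate to a copper allenylidene that the DBU-derived phenoxide of 4 captures at the tertiary carbon; DBU fully ionises the single remaining (chelated) hydroxyl, so the ether can form on no other oxygen.

Step 4
Reactants: 7 the aryl 1,1-dimethylpropargyl ether
Product: 10 1-[5,7-bis(methoxymethoxy)-2,2-dimethyl-2H-chromen-8-yl]butan-1-one, via allenylphenol 8 (not isolated), via quinone methide 9 (not isolated)
Conditions: o-xylene (0.05 M), 140 °C, Ar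
Reagents that add atoms: none
Why: On heating, the ether undergoes an aromatic propargyl Claisen ([3,3]) shift to the only unsubstituted ortho carbon, which forms the C4–C4a bond and, after enolisation, allenylphenol 8. A 1,5-hydrogen shift from the phenolic O–H to the central allene carbon then gives the (Z)-ortho-quinone methide 9, and a thermally allowed disrotatory oxa-6π electrocyclisation of its carbonyl oxygen onto the CMe2 terminus forms the O1–C2 bond and closes the pyran ring. The closest known reaction type is the thermal conversion of aryl 1,1-dimethylpropargyl ethers into 2,2-dimethyl-2H-chromenes. No stereocentre is created, so only regiochemistry has to be controlled. The other ortho carbon carries the butyryl group, so a shift to it gives a dienone that cannot enolise and returns to 7, and the oxygen that becomes O5 is capped as a MOM ether, so 9 can close only through the oxygen that carried the ether, which therefore becomes O1 next to C8. The geminal methyl groups accelerate both the sigmatropic shift and the ring closure, so a neutral solvent at 140 °C should be enough and the MOM acetals and the ketone remain untouched.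

Step 5
Reactants: 10 the bis-MOM chromene
Product: 11 1-(5,7-dihydroxy-2,2-dimethyl-2H-chromen-8-yl)butan-1-one
Conditions: 3 M aq. HCl, MeOH, 45 °C
Reagents that add atoms: none
Why: Acid-catalysed acetal exchange with methanol releases both phenols while dimethoxymethane is formed, under conditions mild enough for the acyl-deactivated 2,2-dimethylchromene.

Step 6
Reactants: 11 the chromene diol; 12 N,N-dimethylmethyleneiminium iodide
Product: 13 1-{6-[(dimethylamino)methyl]-5,7-dihydroxy-2,2-dimethyl-2H-chromen-8-yl}butan-1-one
Conditions: 12 (1.05 equiv), CH2Cl2, 0 °C to rt; then aq. NaHCO3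
Reagents that add atoms: none
Why: Mannich reaction of the preformed iminium ion with the phloroglucinol-type ring, which has a single free aromatic carbon (C6, flanked by both hydroxyls), so only one aminomethyl phenol can form.

Step 7
Reactants: 13 the ring C Mannich base; 3 butyrylphloroglucinol
Product: 15 1-{3-[(8-butanoyl-5,7-dihydroxy-2,2-dimethyl-2H-chromen-6-yl)methyl]-2,4,6-trihydroxyphenyl}butan-1-one, via quinone methide 14 (not isolated)
Conditions: 3 (4 equiv), 1,4-dioxane, 80 °C
Reagents that add atoms: none
Why: Warming expels dimethylamine from the ortho-hydroxybenzylamine to give ortho-quinone methide 14, which is captured in a Michael-type (Friedel–Crafts) alkylation by a ring carbon of 3, the large excess of the symmetric nucleophile keeping double alkylation low.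

Step 8
Reactants: 15 the ring B–ring C dimer; 12 N,N-dimethylmethyleneiminium iodide
Product: 16 1-{3-[(8-butanoyl-5,7-dihydroxy-2,2-dimethyl-2H-chromen-6-yl)methyl]-5-[(dimethylamino)methyl]-2,4,6-trihydroxyphenyl}butan-1-one
Conditions: 12 (1.0 equiv), CH2Cl2/MeCN, 0 °C to rt; then aq. NaHCO3
Reagents that add atoms: none
Why: Second Mannich reaction, directed to ring B because it holds the only unsubstituted aromatic carbon left in 15.

Step 9
Reactants: 17 2-methylphloroglucinol (2-methylbenzene-1,3,5-triol); 18 acetyl chloride
Product: 19 1-(2,4,6-trihydroxy-3-methylphenyl)ethan-1-one (methylphloroacetophenone)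
Conditions: 18 (1.05 equiv), AlCl3 (3.5 equiv), CH2Cl2/MeNO2, 0 °C to rt; then ice/1 M HCl
Reagents that add atoms: none
Why: Friedel–Crafts acetylation at one of the two equivalent free ring carbons of the triol, with the same self-limiting behaviour as in step 1.

Step 10
Reactants: 20 geraniol
Product: 21 (2E)-3,7-dimethylocta-2,6-dien-1-yl methyl carbonate (geranyl methyl carbonate)
Conditions: ClCO2Me, pyridine, CH2Cl2, 0 °C
Reagents that add atoms: methyl chloroformate, COC(=O)Cl
Why: Acylation of the primary allylic alcohol by the chloroformate gives the carbonate without touching the alkenes, so the E geometry of geraniol is carried over.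

Step 11
Reactants: 19 methylphloroacetophenone; 21 geranyl methyl carbonate
Product: 22 (4R)-2-acetyl-4-[(2E)-3,7-dimethylocta-2,6-dien-1-yl]-3,5-dihydroxy-4-methylcyclohexa-2,5-dien-1-one (ring A)
Conditions: Pd2(dba)3·CHCl3 (2.5 mol %), trans-N,N'-bis[2-(diphenylphosphino)benzoyl]cyclohexane-1,2-diamine (7.5 mol %) of the handedness that gives the (4R) product, THF, 0 °C to rt
Reagents that add atoms: none
Why: Proposed new method: zerovalent palladium ionises carbonate 21 to a syn-geranyl π-allyl complex and methoxide, the methoxide deprotonates 19, and the phenoxide should attack the unsubstituted allyl terminus (keeping the E alkene) through its methyl-bearing ring carbon, the most electron-rich ring carbon (the same preference turns acylphloroglucinols into acylfilicinic acids on double C-methylation), while any O-geranyl ether is re-ionised; the chiral pocket of the bisphosphine selects one face of that carbon and so sets the quaternary stereocentre; the closest known reaction types are the Pd-catalysed asymmetric allylic dearomatisation of naphthols, the Pd-catalysed asymmetric geranylation of prochiral oxindole enolates and the base-mediated alkylative dearomatisation of C-methyl acylphloroglucinols.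

Step 12
Reactants: 16 the dimer Mannich base; 22 ring A
Product: 24 (4R)-2-acetyl-6-({3-butanoyl-5-[(8-butanoyl-5,7-dihydroxy-2,2-dimethyl-2H-chromen-6-yl)methyl]-2,4,6-trihydroxyphenyl}methyl)-4-[(2E)-3,7-dimethylocta-2,6-dien-1-yl]-3,5-dihydroxy-4-methylcyclohexa-2,5-dien-1-one (CNP0103039.1), via quinone methide 23 (not isolated)
Conditions: 22 (1.2 equiv), 1,4-dioxane, 60 °C
Reagents that add atoms: none
Why: Thermal loss of dimethylamine from 16 gives quinone methide 23, and the strongly nucleophilic enolic carbon C6 of triketone 22 (its only CH between two carbonyl-type carbons) adds in a Michael reaction to form the second methylene bridge, leaving the quaternary stereocentre untouched.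

**Compound list**

1 | phloroglucinol | Oc1cc(O)cc(O)c1 | starting material
2 | butyryl chloride | CCCC(=O)Cl | starting material
3 | 1-(2,4,6-trihydroxyphenyl)butan-1-one | CCCC(=O)c1c(O)cc(O)cc1O | intermediate
4 | 1-[2-hydroxy-4,6-bis(methoxymethoxy)phenyl]butan-1-one | CCCC(=O)c1c(O)cc(OCOC)cc1OCOC | intermediate
5 | 2-methylbut-3-yn-2-ol | CC(C)(O)C#C | starting material
6 | 2-methylbut-3-yn-2-yl trifluoroacetate (transient) | CC(C)(C#C)OC(=O)C(F)(F)F | intermediate
7 | 1-[2-(2-methylbut-3-yn-2-yloxy)-4,6-bis(methoxymethoxy)phenyl]butan-1-one | CCCC(=O)c1c(OC(C)(C)C#C)cc(OCOC)cc1OCOC | intermediate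
8 | 1-[2-hydroxy-4,6-bis(methoxymethoxy)-3-(3-methylbuta-1,2-dien-1-yl)phenyl]butan-1-one (transient) | CCCC(=O)c1c(O)c(C=C=C(C)C)c(OCOC)cc1OCOC | intermediate
9 | (6Z)-2-butanoyl-3,5-bis(methoxymethoxy)-6-(3-methylbut-2-en-1-ylidene)cyclohexa-2,4-dien-1-one (transient) | CCCC(=O)C1=C(OCOC)C=C(OCOC)/C(=C/C=C(C)C)C1=O | intermediate
10 | 1-[5,7-bis(methoxymethoxy)-2,2-dimethyl-2H-chromen-8-yl]butan-1-one | CCCC(=O)c1c(OCOC)cc(OCOC)c2C=CC(C)(C)Oc12 | intermediate
11 | 1-(5,7-dihydroxy-2,2-dimethyl-2H-chromen-8-yl)butan-1-one | CCCC(=O)c1c(O)cc(O)c2C=CC(C)(C)Oc12 | intermediate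
12 | N,N-dimethylmethyleneiminium iodide | C=[N+](C)C.[I-] | starting material
13 | 1-{6-[(dimethylamino)methyl]-5,7-dihydroxy-2,2-dimethyl-2H-chromen-8-yl}butan-1-one | CCCC(=O)c1c(O)c(CN(C)C)c(O)c2C=CC(C)(C)Oc12 | intermediate
14 | 8-butanoyl-7-hydroxy-2,2-dimethyl-6-methylidene-2H-chromen-5(6H)-one (transient) | CCCC(=O)C1=C(O)C(=C)C(=O)C2=C1OC(C)(C)C=C2 | intermediate
15 | 1-{3-[(8-butanoyl-5,7-dihydroxy-2,2-dimethyl-2H-chromen-6-yl)methyl]-2,4,6-trihydroxyphenyl}butan-1-one | CCCC(=O)c1c(O)cc(O)c(Cc2c(O)c3c(c(C(=O)CCC)c2O)OC(C)(C)C=C3)c1O | intermediate
16 | 1-{3-[(8-butanoyl-5,7-dihydroxy-2,2-dimethyl-2H-chromen-6-yl)methyl]-5-[(dimethylamino)methyl]-2,4,6-trihydroxyphenyl}butan-1-one | CCCC(=O)c1c(O)c(CN(C)C)c(O)c(Cc2c(O)c3c(c(C(=O)CCC)c2O)OC(C)(C)C=C3)c1O | intermediate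
17 | 2-methylbenzene-1,3,5-triol (2-methylphloroglucinol) | Cc1c(O)cc(O)cc1O | starting material
18 | acetyl chloride | CC(=O)Cl | starting material
19 | 1-(2,4,6-trihydroxy-3-methylphenyl)ethan-1-one | CC(=O)c1c(O)cc(O)c(C)c1O | intermediate
20 | geraniol, (2E)-3,7-dimethylocta-2,6-dien-1-ol | CC(C)=CCC/C(C)=C/CO | starting material
21 | (2E)-3,7-dimethylocta-2,6-dien-1-yl methyl carbonate | COC(=O)OC/C=C(\C)CCC=C(C)C | intermediate
22 | (4R)-2-acetyl-4-[(2E)-3,7-dimethylocta-2,6-dien-1-yl]-3,5-dihydroxy-4-methylcyclohexa-2,5-dien-1-one | O=C1C=C(O)[C@@](C)(C/C=C(\C)CCC=C(C)C)C(O)=C1C(C)=O | intermediate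
23 | ortho-quinone methide of ring B formed from 16 by loss of dimethylamine (transient) | CCCC(=O)C1=C(O)C(=C)C(=O)C(Cc2c(O)c3c(c(C(=O)CCC)c2O)OC(C)(C)C=C3)=C1O | intermediate
24 | CNP0103039.1, (4R)-2-acetyl-6-({3-butanoyl-5-[(8-butanoyl-5,7-dihydroxy-2,2-dimethyl-2H-chromen-6-yl)methyl]-2,4,6-trihydroxyphenyl}methyl)-4-[(2E)-3,7-dimethylocta-2,6-dien-1-yl]-3,5-dihydroxy-4-methylcyclohexa-2,5-dien-1-one | CCCC(=O)c1c(O)c(CC2=C(O)[C@@](C)(C/C=C(\C)CCC=C(C)C)C(O)=C(C(C)=O)C2=O)c(O)c(Cc2c(O)c3c(c(C(=O)CCC)c2O)OC(C)(C)C=C3)c1O | target

**Step count**

Total: 12 steps. Longest linear sequence: 9 steps (steps 1 to 8, then step 12). Ring A is made in 3 steps (9 to 11) and joins in step 12.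

**Steps most likely to fail**

Step 11 (proposed new method). Three processes may spoil it:
- The geranyl–palladium complex may attack the unsubstituted ring carbon, or oxygen, in place of the methyl-bearing carbon.
- Facial discrimination may be weak, because the two flanks of the reacting carbon differ only through the remote acetyl group.
- The dearomatised product may be re-ionised by zerovalent palladium, which would erode the enantiomeric purity and drain material to the aromatic regioisomer.

The fallback uses known chemistry and sets out from 19. Geranyl bromide (commercial, 1.0 equiv) and NaOMe in MeOH at 0 °C, the base-mediated alkylative dearomatisation used for C-methyl acylphloroglucinols, should give the racemic dienone F1. Preparative supercritical-fluid chromatography on an amylose tris(3,5-dimethylphenylcarbamate) phase then separates the enantiomers. The (R)-enantiomer, assigned by comparison of its circular dichroism with calculation, is 22, where the route is rejoined. The same separation can polish material of incomplete enantiomeric purity from step 11.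

Step 12. In the warm, amine-containing mixture the methylene bridges may cleave by retro-Michael reaction and re-add with exchange of ring partners. Quinone methide 23 may condense with itself, and the triketone may be alkylated on oxygen. The fallback reverses the polarity of the union and sets out from 22 and 15. Ring A 22 with iminium salt 12 in CH2Cl2 at 0 °C should give the Mannich base of ring A F2. Gentle warming of F2 with dimer 15 in dioxane at 50 °C releases the methylidene trione F3 (configuration as in 22), a strong Michael acceptor. The single free aromatic carbon of ring B in 15 captures it, which gives 24 directly.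

Step 3. The tertiary propargylic ester may eliminate to the enyne before the weakly nucleophilic, chelated phenoxide captures the copper allenylidene, so conversion may stall. The fallback sets out from 4 and comes back at 10 without a propargyl ether and without a new compound (F0). Phenol 4 is condensed with 3-methylbut-2-enal under ethylenediammonium diacetate catalysis in xylene at 140 °C (Knoevenagel-type condensation at the carbon next to the free hydroxyl). Loss of water gives the same quinone methide 9, which closes by the same oxa-6π electrocyclisation to 10. Because only the chelated hydroxyl is free, attack at the other ring carbon cannot lead to a chromene and is reversible, so the regiochemistry is again fixed by that oxygen.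

**Further compounds**

F1 | step 11 | racemic 2-acetyl-4-[(2E)-3,7-dimethylocta-2,6-dien-1-yl]-3,5-dihydroxy-4-methylcyclohexa-2,5-dien-1-one | O=C1C=C(O)C(C)(C/C=C(\C)CCC=C(C)C)C(O)=C1C(C)=O
F2 | step 12 | (4R)-2-acetyl-6-[(dimethylamino)methyl]-4-[(2E)-3,7-dimethylocta-2,6-dien-1-yl]-3,5-dihydroxy-4-methylcyclohexa-2,5-dien-1-one | CN(C)CC1=C(O)[C@@](C)(C/C=C(\C)CCC=C(C)C)C(O)=C(C(C)=O)C1=O
F3 | step 12 | 6-methylidene trione released from F2 by loss of dimethylamine, configuration as in 22 | C=C1C(=O)[C@@](C)(C/C=C(\C)CCC=C(C)C)C(O)=C(C(C)=O)C1=O
F0 | step 3 | none | none
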